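**Retrosynthetic overview**
1. Target (5,5'-linked dimer of dihydroferulic acid) ⇐ hydrogenolysis of two benzyl ethers ⇐ saponification ⇐ O-methylation of a biaryl diester whose ring A has a free C3 hydroxyl beside a benzylated C4 oxygen (each ring numbered C1 chain, C3 OMe, C4 OH, C5 biaryl carbon).
2. The strategy rests on ring A (C1–C6) and its vicinal C3/C4 oxygens. The ring is cut at C6–C1 and C4–C5: C5 and C6 are the carbonyl and methyl carbons of an acetyl group on C5 of ring B, and C1–C4 are the two alkyne carbons, the ketone carbon and the benzyloxymethyl carbon of methyl 7-benzyloxy-6-oxohept-4-ynoate.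
3. Acetyl arene ⇐ Stille acetylation of the aryl bromide ⇐ benzylation ⇐ ortho bromination ⇐ esterification of dihydroferulic acid. Alkynone ⇐ acyl Sonogashira coupling of methyl pent-4-ynoate with benzyloxyacetyl chloride.
4. Ring order: ring B is bought with dihydroferulic acid; ring A is the only ring made, by Michael–aldol benzannulation on the acetyl group.

Key step: step 6

Remark on the chemistry: the target has no stereocenter, and with one ortho oxygen per ring the biaryl axis is assumed to rotate freely, so nothing stereochemical has to be set. Locants C1–C6 in the text are the ring locants defined above; compound names use systematic numbering.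

**Route**

Step 1
Reactants: 1 dihydroferulic acid, 3-(4-hydroxy-3-methoxyphenyl)propanoic acid
Product: 2 methyl 3-(4-hydroxy-3-methoxyphenyl)propanoate
Conditions: MeOH, H2SO4 (cat.), reflux
Reagents that add atoms: methanol, CO
Why: Fischer esterification driven by methanol as solvent should convert the acid cleanly, the phenol being inert under these conditions.

Step 2
Reactants: 2 methyl 3-(4-hydroxy-3-methoxyphenyl)propanoate
Product: 3 methyl 3-(3-bromo-4-hydroxy-5-methoxyphenyl)propanoate
Conditions: NBS (1.0 equiv), i-Pr2NH (10 mol %), CH2Cl2, 0 °C to rt, dark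
Reagents that add atoms: N-bromosuccinimide, O=C1CCC(=O)N1Br
Why: Amine-catalysed electrophilic aromatic bromination of a phenol, in which the N-bromoamine delivers bromine within a hydrogen-bonded complex to the carbon ortho to the hydroxyl; the para position carries the chain and the other ortho position the methoxy group, so only C5 is open.

Step 3
Reactants: 3 methyl 3-(3-bromo-4-hydroxy-5-methoxyphenyl)propanoate
Product: 4 methyl 3-(4-benzyloxy-3-bromo-5-methoxyphenyl)propanoate
Conditions: BnBr (1.2 equiv), K2CO3 (2 equiv), DMF, rt
Reagents that add atoms: benzyl bromide, BrCc1ccccc1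
Why: Williamson ether synthesis on the phenoxide should proceed without touching the methyl ester or the aryl bromide.

Step 4
Reactants: 4 methyl 3-(4-benzyloxy-3-bromo-5-methoxyphenyl)propanoate
Product: 6 methyl 3-(3-acetyl-4-benzyloxy-5-methoxyphenyl)propanoate, via enol ether 5 (not isolated)
Conditions: tributyl(1-ethoxyvinyl)stannane (1.3 equiv), PdCl2(PPh3)2 (5 mol %), toluene, 100 °C; then 1 M HCl, THF, rt
Reagents that add atoms: tributyl(1-ethoxyvinyl)stannane, CCCC[Sn](CCCC)(CCCC)C(=C)OCC; water, O
Why: Stille coupling with the 1-ethoxyvinyl group as a masked acetyl group (oxidative addition of zerovalent palladium formed from PdCl2(PPh3)2 into the aryl C–Br bond, transmetalation from tin, reductive elimination) gives enol ether 5, which dilute acid should hydrolyse to the methyl ketone without harming the benzyl ether or the ester.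

Step 5
Reactants: 7 methyl pent-4-ynoate; 8 benzyloxyacetyl chloride
Product: 9 methyl 7-benzyloxy-6-oxohept-4-ynoate
Conditions: PdCl2(PPh3)2 (2 mol %), CuI (4 mol %), Et3N (1.1 equiv, added last, dropwise), THF, 0 °C to rt
Reagents that add atoms: none
Why: Acyl Sonogashira coupling, in which the acid chloride adds oxidatively to zerovalent palladium, the copper acetylide formed from 7, CuI and Et3N transmetalates, and reductive elimination gives the ynone; the methyl ester and benzyl ether are spectators.

Step 6
Reactants: 6 methyl 3-(3-acetyl-4-benzyloxy-5-methoxyphenyl)propanoate (1.5 equiv); 9 methyl 7-benzyloxy-6-oxohept-4-ynoate (1.0 equiv)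
Product: 13 dimethyl 3,3'-[2,2'-bis(benzyloxy)-3-hydroxy-3'-methoxy-[1,1'-biphenyl]-5,5'-diyl]dipropanoate, via Michael adduct 10 (not isolated), via aldol adduct 11 (not isolated), via cyclohexadienone 12 (not isolated)
Conditions: Cs2CO3 (2 equiv), 4 Å molecular sieves, DMSO, rt, 9 added over several hours by syringe pump; then 60 °C; aq. NH4Cl work-up
Reagents that add atoms: none
Why: Cs2CO3 in DMSO deprotonates the acetyl group of 6 reversibly and the enolate adds in conjugate fashion to the alkyne carbon of 9 that bears the ester chain (bond C6–C1), giving Michael adduct 10, whose alkene geometry equilibrates through the dienolate of the doubly activated C6 methylene. Deprotonation of 10 at the benzyloxy-bearing methylene then lets C4 attack the aryl ketone carbon C5 in a 6-(enolendo)-exo-trig aldol closure to 11, which loses water to cyclohexadienone 12, and 12 tautomerizes irreversibly to phenol 13. The closest known chemistry is the base-mediated Michael–aldol benzannulation of ketones with alkynones, a Robinson-type annulation at the arene oxidation level, and the ring closure is the one by which the ene-1,5-dione pseudobases of 2-alkylpyrylium salts pass into phenols. No stereocenter is formed. The step needs conjugate in place of direct carbonyl addition, cross-reaction in place of self-condensation of 9, and one mode of ring closure: the reversible carbonate conditions should give the first, a low stationary concentration of 9 against an excess of the enolate of 6 the second, and the substrate the third, since the acetyl methyl is the only enolizable position next to the ketone of 6 and any other ketone-enolate aldol in 10 would have to close a four-membered ring. Because the alkynone carbonyl becomes the C3 hydroxyl while the C4 oxygen arrives benzylated, the two neighbouring oxygens of ring A come out differentiated.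

Step 7
Reactants: 13 dimethyl 3,3'-[2,2'-bis(benzyloxy)-3-hydroxy-3'-methoxy-[1,1'-biphenyl]-5,5'-diyl]dipropanoate
Product: 14 dimethyl 3,3'-[2,2'-bis(benzyloxy)-3,3'-dimethoxy-[1,1'-biphenyl]-5,5'-diyl]dipropanoate
Conditions: MeI (1.5 equiv), K2CO3 (2 equiv), acetone, 50 °C
Reagents that add atoms: iodomethane, CI
Why: Williamson methylation of the only free phenol should place the methyl group on the C3 oxygen of ring A and make the two rings identical.

Step 8
Reactants: 14 dimethyl 3,3'-[2,2'-bis(benzyloxy)-3,3'-dimethoxy-[1,1'-biphenyl]-5,5'-diyl]dipropanoate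
Product: 15 3,3'-[2,2'-bis(benzyloxy)-3,3'-dimethoxy-[1,1'-biphenyl]-5,5'-diyl]dipropanoic acid
Conditions: LiOH·H2O (5 equiv), THF/MeOH/H2O, rt; then 1 M HCl to pH 2
Reagents that add atoms: lithium hydroxide (as hydroxide), [Li+].[OH-]
Why: Saponification by acyl–oxygen cleavage should hydrolyse both methyl esters while the benzyl and methyl aryl ethers are inert to hydroxide, and the phenols are still protected during the basic step.

Step 9
Reactants: 15 3,3'-[2,2'-bis(benzyloxy)-3,3'-dimethoxy-[1,1'-biphenyl]-5,5'-diyl]dipropanoic acid
Product: 16 3,3'-(2,2'-dihydroxy-3,3'-dimethoxy-[1,1'-biphenyl]-5,5'-diyl)dipropanoic acid (target, CNP0122720.0)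
Conditions: H2 (1 atm), 10% Pd/C, EtOAc/EtOH, rt
Reagents that add atoms: none
Why: Catalytic hydrogenolysis of the two benzyl aryl ethers should free both phenols under neutral conditions, leaving the arenes, methyl ethers and acids untouched and the product salt-free after filtration.

**Compound list**
1 | dihydroferulic acid, 3-(4-hydroxy-3-methoxyphenyl)propanoic acid | COc1cc(CCC(=O)O)ccc1O | starting material
2 | methyl 3-(4-hydroxy-3-methoxyphenyl)propanoate | COC(=O)CCc1ccc(O)c(OC)c1 | intermediate
3 | methyl 3-(3-bromo-4-hydroxy-5-methoxyphenyl)propanoate | COC(=O)CCc1cc(Br)c(O)c(OC)c1 | intermediate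
4 | methyl 3-(4-benzyloxy-3-bromo-5-methoxyphenyl)propanoate | COC(=O)CCc1cc(Br)c(OCc2ccccc2)c(OC)c1 | intermediate
5 | methyl 3-[4-benzyloxy-3-(1-ethoxyvinyl)-5-methoxyphenyl]propanoate (enol ether, not isolated) | COC(=O)CCc1cc(OC)c(OCc2ccccc2)c(C(=C)OCC)c1 | intermediate
6 | methyl 3-(3-acetyl-4-benzyloxy-5-methoxyphenyl)propanoate | COC(=O)CCc1cc(OC)c(OCc2ccccc2)c(C(C)=O)c1 | intermediate
7 | methyl pent-4-ynoate | C#CCCC(=O)OC | starting material
8 | benzyloxyacetyl chloride | O=C(Cl)COCc1ccccc1 | starting material
9 | methyl 7-benzyloxy-6-oxohept-4-ynoate | COC(=O)CCC#CC(=O)COCc1ccccc1 | intermediate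
10 | methyl 7-benzyloxy-4-{2-[2-benzyloxy-3-methoxy-5-(3-methoxy-3-oxopropyl)phenyl]-2-oxoethyl}-6-oxohept-4-enoate (Michael adduct, equilibrating E/Z mixture, not isolated) | COC(=O)CCC(CC(=O)c1cc(CCC(=O)OC)cc(OC)c1OCc1ccccc1)=CC(=O)COCc1ccccc1 | intermediate
11 | methyl 3-{4-benzyloxy-5-[2-benzyloxy-3-methoxy-5-(3-methoxy-3-oxopropyl)phenyl]-5-hydroxy-3-oxocyclohex-1-en-1-yl}propanoate (aldol adduct, diastereomer mixture, not isolated) | COC(=O)CCC1=CC(=O)C(OCc2ccccc2)C(O)(c2cc(CCC(=O)OC)cc(OC)c2OCc2ccccc2)C1 | intermediate
12 | methyl 3-{4-benzyloxy-5-[2-benzyloxy-3-methoxy-5-(3-methoxy-3-oxopropyl)phenyl]-3-oxocyclohexa-1,4-dien-1-yl}propanoate (cyclohexadienone, not isolated) | COC(=O)CCC1=CC(=O)C(OCc2ccccc2)=C(c2cc(CCC(=O)OC)cc(OC)c2OCc2ccccc2)C1 | intermediate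
13 | dimethyl 3,3'-[2,2'-bis(benzyloxy)-3-hydroxy-3'-methoxy-[1,1'-biphenyl]-5,5'-diyl]dipropanoate | COC(=O)CCc1cc(O)c(OCc2ccccc2)c(-c2cc(CCC(=O)OC)cc(OC)c2OCc2ccccc2)c1 | intermediate
14 | dimethyl 3,3'-[2,2'-bis(benzyloxy)-3,3'-dimethoxy-[1,1'-biphenyl]-5,5'-diyl]dipropanoate | COC(=O)CCc1cc(OC)c(OCc2ccccc2)c(-c2cc(CCC(=O)OC)cc(OC)c2OCc2ccccc2)c1 | intermediate
15 | 3,3'-[2,2'-bis(benzyloxy)-3,3'-dimethoxy-[1,1'-biphenyl]-5,5'-diyl]dipropanoic acid | O=C(O)CCc1cc(OC)c(OCc2ccccc2)c(-c2cc(CCC(=O)O)cc(OC)c2OCc2ccccc2)c1 | intermediate
16 | 3,3'-(2,2'-dihydroxy-3,3'-dimethoxy-[1,1'-biphenyl]-5,5'-diyl)dipropanoic acid | COc1cc(CCC(=O)O)cc(-c2cc(CCC(=O)O)cc(OC)c2O)c1O | target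

**Step count**
Total: 9 steps. Longest linear sequence: 8 steps (steps 1, 2, 3, 4, 6, 7, 8, 9); step 5 is the one-step side branch.

**Steps most likely to fail and their fallbacks**

1. Step 6, the benzannulation. The alkynone may be used up before it meets the ketone enolate, either by self-condensation through its own alpha-benzyloxy enolate or by base-induced isomerization through the propargylic methylene to an allenone and on to a conjugated dienone. The sequence may also stall after the conjugate addition, because the aryl ketone is hindered and electron-rich and the aldol closure is slow. The phenoxide of the product may in addition capture fresh alkynone by oxa-Michael addition. The fallback gives up ring construction and makes the biaryl bond by cross-coupling. It sets out from bromide 4: Miyaura borylation (B2pin2, PdCl2(dppf), KOAc, dioxane, 90 °C) should give the pinacol boronate methyl 3-[4-benzyloxy-3-methoxy-5-(4,4,5,5-tetramethyl-1,3,2-dioxaborolan-2-yl)phenyl]propanoate F1. Suzuki–Miyaura coupling of F1 with a second equivalent of 4 (Pd(OAc)2, SPhos, K3PO4, toluene/H2O, 90 °C) should then give the symmetric biaryl directly. The fallback comes back to the route at compound 14, so step 7 is no longer needed.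

2. Step 5, the acyl Sonogashira coupling. Triethylamine may dehydrochlorinate the alpha-alkoxy acid chloride to benzyloxyketene, which dimerizes or oligomerizes, and the amine may also degrade the base-sensitive ynone as it forms. The fallback avoids any amine by moving the acylation to a preformed alkynylstannane. It sets out from alkyne 7: stannylation (Bu3SnOMe, ZnBr2 (5 mol %), THF, rt) should give methyl 5-(tributylstannyl)pent-4-ynoate F2. Base-free Stille acylation of F2 with acid chloride 8 (PdCl2(PPh3)2, 1,2-dichloroethane, 60 °C) should give the ynone. The fallback comes back to the route at compound 9.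

3. Step 2, the ortho bromination. Substitution may compete at the position para to the methoxy group, and a second bromination may follow the first, which would lower the yield of the single regioisomer the Stille step needs. The fallback installs the acetyl carbon by chelation-directed formylation, where only the position ortho to the hydroxyl can react, and bypasses steps 2 to 4. It sets out from phenol 2: magnesium-phenoxide-directed ortho formylation (MgCl2, Et3N, paraformaldehyde, MeCN, reflux) should give methyl 3-(3-formyl-4-hydroxy-5-methoxyphenyl)propanoate F3. Benzylation (BnBr, K2CO3, DMF) should give methyl 3-(4-benzyloxy-3-formyl-5-methoxyphenyl)propanoate F4. Chemoselective addition of MeMgBr to the aldehyde (1.05 equiv, THF, −78 °C) should give racemic methyl 3-[4-benzyloxy-3-(1-hydroxyethyl)-5-methoxyphenyl]propanoate F5, and Dess–Martin oxidation (CH2Cl2, rt) should give the methyl ketone. The fallback comes back to the route at compound 6.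

**Further compounds**
F1 | step 6 | methyl 3-[4-benzyloxy-3-methoxy-5-(4,4,5,5-tetramethyl-1,3,2-dioxaborolan-2-yl)phenyl]propanoate | COC(=O)CCc1cc(OC)c(OCc2ccccc2)c(B2OC(C)(C)C(C)(C)O2)c1
F2 | step 5 | methyl 5-(tributylstannyl)pent-4-ynoate | COC(=O)CCC#C[Sn](CCCC)(CCCC)CCCC
F3 | step 2 | methyl 3-(3-formyl-4-hydroxy-5-methoxyphenyl)propanoate | COC(=O)CCc1cc(C=O)c(O)c(OC)c1
F4 | step 2 | methyl 3-(4-benzyloxy-3-formyl-5-methoxyphenyl)propanoate | COC(=O)CCc1cc(C=O)c(OCc2ccccc2)c(OC)c1
F5 | step 2 | methyl 3-[4-benzyloxy-3-(1-hydroxyethyl)-5-methoxyphenyl]propanoate (racemic) | COC(=O)CCc1cc(C(C)O)c(OCc2ccccc2)c(OC)c1
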